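Read Tuesday's flask at 25 h, well past its last reading at 10.0 h, and watch the slow tail of E, not its peak.

common to all: Z 0.059 M

| flask | D | remark | time |
|---|---|---|---|
| Tuesday's | 0.18 M | the very flask that is asked about, followed so far |  |
| Wednesday's | 0.090 M | run made earlier |  |
| flask | 0.180 M |  | 25 h |

- Tuesday's (time / h: E / %, J / %, Z / %): 0.833: 8, 1, 61; 1.33: 15, 0, 48; 2.00: 21, 2, 46; 3.00: 21, 0, 38; 4.00: 21, 4, 37; 6.00: 17, 4, 31; 10.0: 12, 4, 30
- Wednesday's (time / h: E / %, J / %, Z / %): 0.500: 1, 0, 86; 1.50: 10, 1, 70; 3.00: 16, 0, 57; 4.00: 15, 4, 54; 6.00: 14, 1, 53; 8.00: 11, 4, 52; 10.0: 9, 0, 49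

(standard deviation of a reading: 2 percentage points)



* equivalents of D to Z, everything else as given, that leave most E at 25 h
* the amount of E then, in percent of the Z charged
* the amount of E with the amounts as given

Turn the question round and ask what would leave hardly any E in Tuesday's flask. E's own fall between 4.00 h and 10.0 h, 0.0933 h⁻¹, would have to continue, and that leaves 2.96 % of the charge. E need not follow the seen fraction Z + E + J, since its share of that sum went from 33.9 % to 26.1 % between those readings; so reckon the other case too, in which the share stops shrinking. Take the tail rate 0.0307 h⁻¹, the pseudo-first-order fall of that summed fraction between two late readings. It is slower than E's own fall. Assume, against that shrinking share, that E's share of the sum holds from the last reading on, and integrate: E(t) = E(last) exp(−tail rate × elapsed time). This gives 7.58 % at 25 h, a rough figure, since it rests on single readings with their scatter.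

The forecast gave less, 6 %, and 7 % at 4.5 equiv, expecting “a broad, shallow optimum”.

Tuesday's flask gives 9.30 % at 25 h, more than reckoned, and the best charge is 4.61 equiv, with 10.1 %.

    Z + D ⇌ G + X (K = 0.480, k = 0.00107 M⁻¹ s⁻¹)
    X + D ⇌ G + E (K = 1.13, k = 0.00177 M⁻¹ s⁻¹)
    E + D ⇌ G + L (K = 1.80, k = 8.10 × 10⁻⁴ M⁻¹ s⁻¹)
    L + D ⇌ G + J (K = 0.162, k = 2.68 × 10⁻⁴ M⁻¹ s⁻¹)
    E → Q (k = 3.08 × 10⁻⁵ s⁻¹)

Read the tail rate again in this flask, between 12.5 h and 25 h: the simulated fractions give 0.0149 h⁻¹, slower than the rate from the readings. Carry it from 9.30 % to the same flask read at 4.0 d: the integrated form gives 3.23 % of E, and that neighbour holds 2.76 %.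

(All runs were computed with constants of no real substance, and the scatter is random.)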